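All runs come from a simulation on assumed constants; noise was put on by code.

4 questions stand on one flask, followed so far as the beta run, and they hang on one share of its partner.

in all of them: substrate 25 mM; initiator 1.2 mM
- beta: partner 25 mM; temperature −20 °C; the very flask that is asked about, followed so far
- gamma: partner 25 mM; temperature −14 °C; run made earlier
- flask: partner 25.0 mM; temperature −20 °C; time 30 min

- beta (time / min: target / %, substrate / %): 1.50: 21.2, 78.8; 5.00: 46.8, 52.8; 8.00: 57.7, 41.7; 12.0: 65.0, 35.1; 20.0: 70.2, 29.1; 25.0: 71.2, 27.8; 30.0: 71.7, 27.7
- gamma (time / min: target / %, substrate / %): 1.50: 32.9, 66.8; 5.00: 60.0, 39.3; 8.00: 66.7, 32.3; 12.0: 71.0, 28.6; 20.0: 71.3, 27.5; 25.0: 71.5, 26.3; 30.0: 71.9, 25.6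

(each reading ± 0.3 percentage points)

- north-east: at 30 min take out 90% of the by-product then present, then wait 1.0 h
- south-east: change nothing and wait 1.0 h more
- south-west: at 30 min raise the temperature by 15 K, then wait 1.0 h
- east: at 30 min add partner, 100% of the amount charged, then wait 1.0 h

- target, in percent of the substrate first charged, at 30 min
- what to do for the largest gain in target; "none" if nothing gains more than 2 percentage points (north-east / south-east / south-west / east / none)
- target present, in percent of the substrate first charged, after north-east
- target present, in percent of the substrate first charged, after east

- additions leave the volume as it is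
- the earlier runs were read with a standard deviation of 0.3 percentage points

The flask reads 71.7% of target at 30 min, and that reading answers "now". The stop needs a reason. In the gamma run substrate falls from 28.6% to 25.6% over the last readings, yet target goes from 71.0% to 71.9%. A step held in balance returns target when substrate drains, so the stop is read as the end of partner, which the readings do not show, while substrate in the flask still stands at 27.7%. The charges are equal, and one partner is taken to make one target, so each partner molecule meets a fork: into target, or away by a side path. In the flask 71.7% of the charged partner ended as target; this fraction is the capture share.

Over its last two intervals the flask gained 1 point, then 0.5 points, half as much, so a tail that keeps halving has about that last step still to give. Waiting, heating and taking out by-product bring no partner, so north-east reaches about 72.2%, a gain below 2 points. East brings a fresh charge of partner, and at the capture share that offers 71.7% of a charge as target, more than the substrate left. Substrate then becomes the limiting reagent, and target tops out near the sum 99.4%.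

The weak link is the share itself, since fresh partner meets a flask with less substrate than the recipe had. But east needs a share of just 27.7%, well under the capture share, and the further 1.0 h is far longer than the 5.00 min that took substrate to 52.8%. So east stands as the choice.

The forecast differs on both amounts, giving 71.6%, east, 83% and 88%, on the ground that “That indicates a true equilibrium”.

The flask gives 71.7%, with east best: 72.1% after north-east and 98.9% after east.

    2 first chain carrier → ended chains A (k = 1.10 × 10⁷ /M/s, Ea = 19.0 kJ/mol)
    initiator → 2 initiating radical (k = 0.00370 /min, Ea = 85.0 kJ/mol)
    2 second chain carrier → ended chains B (k = 4.00 × 10⁷ /M/s, Ea = 13.0 kJ/mol)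
    partner + first chain carrier ⇌ target + second chain carrier (K = 1.10, k = 36000 /M/s, Ea = 24.0 kJ/mol, ΔH = −37.0 kJ/mol)
    substrate + initiating radical → capped initiator + first chain carrier (k = 2.50 × 10⁵ /M/s, Ea = 21.0 kJ/mol)
    2 partner → self-condensation product (k = 3.00 /M/min, Ea = 58.0 kJ/mol)
    substrate + second chain carrier → by-product + first chain carrier (k = 1.10 × 10⁶ /M/s, Ea = 22.0 kJ/mol)
    (constants at −20 °C)

At 30.0 min the flask holds 0.40% of its partner and 3.49 mM of self-condensation product, which takes two partner each, so 27.9% of the partner charge. A neighbouring flask charged with 62 mM of substrate, other charges held, receives the same partner, so the capture share puts 28.9% of its substrate into target. That neighbour gives 29.0%, with 0.322% of its partner left and 70.6% of its substrate unreacted.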